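**Retrosynthetic overview**

1. Target ⇒ diol (acetylation) ⇒ bis-silyl ether; the 12-membered ring is opened at C3–C4 (reductive hydroalkenylation of a ring-A vinyl group with a 2-bromo-1-alkene).
2. C8–C9 ⇒ stereoinvertive 1,2-alkenyl shift (semipinacol) in the adduct of a C4–C8 alkenylcerium with a trans α-bromo-β-silyloxy bicyclic enone; this sets C9 cis to the C18 oxygen.
3. Five-membered ring ⇒ bromine–lithium exchange/intramolecular acylation of the asymmetric acetate aldol adduct (C18) of a β-bromo enal.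
4. β-Bromo enal ⇒ haloformylation of (S)-2,2-dimethyl-3-vinylcyclohexanone ⇒ asymmetric conjugate vinylation/methylation of 2-methylcyclohexenone (C1, C15).
5. C4–C8 piece ⇒ asymmetric 2-bromoallylation of but-2-ynal (C6), then hydrozirconation–iodination (7E). Ring order: six-membered ring (bought), five-membered ring, macrocycle.

Assumption: atom labels C1–C20 are verticillane-type labels of the target (C1 ring-A methine; C2–C8 bridge with C4 bearing exo-methylene C20, C6 carbinol, C7=C8; C9 ketone α-carbon; C10 ketone; C11=C12 ring fusion; C13, C14; C15 gem-dimethyl carbon; C18 five-ring carbinol). For each chiral catalyst the enantiomer that gives the stated configuration is used, and but-2-ynal is taken as commercially available.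

**Route**

Step 1
Reactants: 1 2-methylcyclohex-2-en-1-one; 2 vinylmagnesium bromide
Product: 4 (S)-2,2-dimethyl-3-vinylcyclohexan-1-one, via magnesium enolate 3 (not isolated)
Conditions: CuBr·SMe2 (5 mol%), 1-[2-(diphenylphosphino)ferrocenyl]ethyldicyclohexylphosphine (Josiphos, 6 mol%; enantiomer chosen for the (S)-ketone), t-BuOMe, −78 °C; then MeI, DMPU, −78 °C → rt
Reagents that add atoms: iodomethane, CI
Why: Copper-catalysed asymmetric conjugate addition with enolate trapping: the chiral monovalent copper–diphosphine complex delivers vinyl to one enone face (sets C1) and the regiodefined magnesium enolate is C-methylated to build the gem-dimethyl carbon C15.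

Step 2
Reactants: 4 (S)-2,2-dimethyl-3-vinylcyclohexan-1-one
Product: 6 (4S)-2-bromo-3,3-dimethyl-4-vinylcyclohex-1-ene-1-carbaldehyde, via iminium bromide 5 (not isolated)
Conditions: PBr3, DMF, CHCl3, 0 → 50 °C; then aq NaOAc, 0 °C
Reagents that add atoms: N,N-dimethylformamide, CN(C)C=O; phosphorus tribromide, BrP(Br)Br; water, O
Why: Vilsmeier–Arnold haloformylation is regiospecific because only C12 is enolisable (C15 is quaternary), giving C11–Br and the C18 aldehyde without touching C1.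

Step 3
Reactants: 6 (4S)-2-bromo-3,3-dimethyl-4-vinylcyclohex-1-ene-1-carbaldehyde; 7 1-(tert-butyldimethylsilyloxy)-1-methoxyethene
Product: 9 methyl (3R)-3-[(4S)-2-bromo-3,3-dimethyl-4-vinylcyclohex-1-en-1-yl]-3-hydroxypropanoate, via trichlorosilyl aldolate 8 (not isolated)
Conditions: SiCl4 (1.5 equiv), (R,R)-bisphosphoramide made of two (R)-N,N′-dimethyl-1,1′-binaphthyl-2,2′-diamine phosphoryl units on an N,N′-dimethylpentane-1,5-diamine tether (5 mol%), i-Pr2NEt (10 mol%), CH2Cl2, −78 °C; then sat. aq NaHCO3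
Reagents that add atoms: none
Why: Lewis-base-catalysed Mukaiyama acetate aldol addition: the phosphoramide-bound trichlorosilyl cation activates the aldehyde and dictates the enolate face, so C18 (R) is set by the catalyst alone (C1 is too remote to interfere).

Step 4
Reactants: 9 methyl (3R)-3-[(4S)-2-bromo-3,3-dimethyl-4-vinylcyclohex-1-en-1-yl]-3-hydroxypropanoate
Product: 12 (3R,6S)-3-[(tert-butyldimethylsilyl)oxy]-7,7-dimethyl-6-vinyl-2,3,4,5,6,7-hexahydro-1H-inden-1-one, via dilithio species 10 (not isolated), via lithium alkoxide 11 (not isolated)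
Conditions: t-BuLi (3.1 equiv), THF/Et2O, −100 → −78 °C; then TBSOTf (2.2 equiv), −78 → −40 °C
Reagents that add atoms: tert-butyldimethylsilyl trifluoromethanesulfonate, CC(C)(C)[Si](C)(C)OS(=O)(=O)C(F)(F)F
Why: Parham cyclisation: bromine–lithium exchange outruns ester attack at −100 °C and the C11 vinyllithium acylates the ester 5-exo-trig to close the cyclopentenone, the lithium alkoxide shielding C18–O until it is silylated in the same flask.

Step 5
Reactants: 12 (3R,6S)-3-[(tert-butyldimethylsilyl)oxy]-7,7-dimethyl-6-vinyl-2,3,4,5,6,7-hexahydro-1H-inden-1-one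
Product: 14 (2R,3S,6S)-2-bromo-3-[(tert-butyldimethylsilyl)oxy]-7,7-dimethyl-6-vinyl-2,3,4,5,6,7-hexahydro-1H-inden-1-one, via silyl dienol ether 13 (not isolated)
Conditions: TMSCl, LiHMDS, THF, −78 °C; then NBS, −78 °C
Reagents that add atoms: N-bromosuccinimide, O=C1CCC(=O)N1Br
Why: Kinetic cross-conjugated enolisation with internal silyl trapping (avoids β-elimination), then electrophilic bromination of the silyl enol ether anti to the neighbouring silyloxy group puts C9–Br trans to C18–O.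

Step 6
Reactants: 15 but-2-ynal; 16 2,3-dibromoprop-1-ene
Product: 19 (S)-2-bromohept-1-en-5-yn-4-ol, via allylchromium species 17 (not isolated), via trimethylsilyl ether 18 (not isolated)
Conditions: CrCl2 (10 mol%), (S)-N-[2-(4-isopropyl-4,5-dihydro-1,3-oxazol-2-yl)-6-methylphenyl]methanesulfonamide (12 mol%), Et3N (20 mol%), Mn powder (2 equiv), TMSCl (1.2 equiv), THF, 0 °C → rt; then 1 M HCl
Reagents that add atoms: none
Why: Catalytic asymmetric Nozaki–Hiyama 2-haloallylation: the ligand-bound trivalent allylchromium adds through a closed six-membered transition state to one aldehyde face and sets C6 (S), while Mn and TMSCl turn the chromium over.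

Step 7
Reactants: 19 (S)-2-bromohept-1-en-5-yn-4-ol
Product: 20 (S)-tert-butyl[(2-bromohept-1-en-5-yn-4-yl)oxy]dimethylsilane
Conditions: TBSCl, imidazole, DMF, rt
Reagents that add atoms: tert-butylchlorodimethylsilane, CC(C)(C)[Si](C)(C)Cl
Why: Standard silylation; the bulky ether makes the following hydrozirconation sterically regioselective and keeps the later organolithium clean.

Step 8
Reactants: 20 (S)-tert-butyl[(2-bromohept-1-en-5-yn-4-yl)oxy]dimethylsilane
Product: 22 (4S,5E)-2-bromo-4-[(tert-butyldimethylsilyl)oxy]-6-iodohepta-1,5-diene, via alkenylzirconocene 21 (not isolated)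
Conditions: Cp2Zr(H)Cl (1.5 equiv), THF, rt → 45 °C; then I2, 0 °C
Reagents that add atoms: iodine, II
Why: Hydrozirconation–iodination: syn addition of Zr–H places zirconium on the methyl-bearing alkyne carbon (remote from the branched silyloxy carbon) and iodinolysis with retention gives the 7E geometry (iodine trans to C6).

Step 9
Reactants: 22 (4S,5E)-2-bromo-4-[(tert-butyldimethylsilyl)oxy]-6-iodohepta-1,5-diene; 14 (2R,3S,6S)-2-bromo-3-[(tert-butyldimethylsilyl)oxy]-7,7-dimethyl-6-vinyl-2,3,4,5,6,7-hexahydro-1H-inden-1-one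
Product: 26 (2S,3R,6S)-2-[(2E,4S)-6-bromo-4-[(tert-butyldimethylsilyl)oxy]hepta-2,6-dien-2-yl]-3-[(tert-butyldimethylsilyl)oxy]-7,7-dimethyl-6-vinyl-2,3,4,5,6,7-hexahydro-1H-inden-1-one, via alkenyllithium 23 (not isolated), via alkenylcerium 24 (not isolated), via bromohydrin alkoxide 25 (not isolated)
Conditions: 22, t-BuLi (2.0 equiv), Et2O, −100 °C; CeCl3, THF, −78 °C; then 14, −78 °C; then ZnBr2 (1.5 equiv), −78 → 25 °C
Reagents that add atoms: none
Why: Organocerium 1,2-addition anti to the C9–Br bond (polar Felkin–Anh) gives the cis-bromohydrin alkoxide with the alkenyl group antiperiplanar to C–Br, and the Lewis-acid-assisted semipinacol (Tiffeneau-type halohydrin) 1,2-alkenyl shift with inversion at C9 forms C8–C9, regenerates the C10 ketone and places the side chain cis to the C18 silyloxy group (C9 S) with the alkene geometry retained.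

Step 10
Reactants: 26 (2S,3R,6S)-2-[(2E,4S)-6-bromo-4-[(tert-butyldimethylsilyl)oxy]hepta-2,6-dien-2-yl]-3-[(tert-butyldimethylsilyl)oxy]-7,7-dimethyl-6-vinyl-2,3,4,5,6,7-hexahydro-1H-inden-1-one
Product: 27 (3S,4E,6S,11R,16R)-6,16-bis[(tert-butyldimethylsilyl)oxy]-4,15,15-trimethyl-8-methylidenetricyclo[9.3.1.1(3,14)]hexadeca-1(14),4-dien-2-one
Conditions: NiBr2·DME (10 mol%), 4,4′-di-tert-butyl-2,2′-bipyridine (12 mol%), (EtO)2MeSiH (2.0 equiv), KF (2.5 equiv), DMA/THF, 0.002 M (syringe pump), 25 °C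
Reagents that add atoms: none
Why: Proposed new method: an intramolecular, macrocyclising nickel hydride hydroalkenylation in which L–Ni–H (from silane and fluoride) inserts only the unhindered monosubstituted C2=C3 olefin anti-Markovnikov to give a primary alkylnickel, oxidative addition of the 2-bromo-1-alkene and C(sp3)–C(sp2) reductive elimination then close the 12-membered ring at C3–C4 while the trisubstituted, exo-methylene and enone olefins stay untouched, closure being favoured because both tethers sit on the same face of the bicyclic core and no stereocentre is formed; the closest known reaction is the intermolecular nickel hydride-catalysed reductive hydroarylation/hydroalkenylation of terminal olefins with aryl or alkenyl halides.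

Step 11
Reactants: 27 (3S,4E,6S,11R,16R)-6,16-bis[(tert-butyldimethylsilyl)oxy]-4,15,15-trimethyl-8-methylidenetricyclo[9.3.1.1(3,14)]hexadeca-1(14),4-dien-2-one
Product: 28 (3S,4E,6S,11R,16R)-6,16-dihydroxy-4,15,15-trimethyl-8-methylidenetricyclo[9.3.1.1(3,14)]hexadeca-1(14),4-dien-2-one
Conditions: HF·pyridine, pyridine, THF, 0 °C → rt
Reagents that add atoms: none
Why: Fluoride-mediated desilylation under buffered, mildly acidic conditions that leave the β-hydroxy enone and the allylic alcohol intact.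

Step 12
Reactants: 28 (3S,4E,6S,11R,16R)-6,16-dihydroxy-4,15,15-trimethyl-8-methylidenetricyclo[9.3.1.1(3,14)]hexadeca-1(14),4-dien-2-one
Product: 29 (3S,4E,6S,11R,16R)-4,15,15-trimethyl-8-methylidene-2-oxotricyclo[9.3.1.1(3,14)]hexadeca-1(14),4-diene-6,16-diyl diacetate (CNP0121312.1)
Conditions: Ac2O, pyridine, DMAP (5 mol%), CH2Cl2, 0 °C
Reagents that add atoms: acetic anhydride, CC(=O)OC(C)=O
Why: Nucleophile-catalysed acylation of both secondary alcohols touches no stereocentre, and weak base at 0 °C avoids elimination of the β-acetoxy ketone.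

**Compound list**

1 | 2-methylcyclohex-2-en-1-one | CC1=CCCCC1=O | starting material
2 | vinylmagnesium bromide | C=C[Mg]Br | starting material
3 | bromomagnesium (3S)-2-methyl-3-vinylcyclohex-1-en-1-olate | C=C[C@@H]1CCCC(O[Mg]Br)=C1C | intermediate
4 | (S)-2,2-dimethyl-3-vinylcyclohexan-1-one | C=C[C@@H]1CCCC(=O)C1(C)C | intermediate
5 | N-{[(4S)-2-bromo-3,3-dimethyl-4-vinylcyclohex-1-en-1-yl]methylidene}-N-methylmethanaminium bromide | C=C[C@@H]1CCC(C=[N+](C)C)=C(Br)C1(C)C.[Br-] | intermediate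
6 | (4S)-2-bromo-3,3-dimethyl-4-vinylcyclohex-1-ene-1-carbaldehyde | C=C[C@@H]1CCC(C=O)=C(Br)C1(C)C | intermediate
7 | 1-(tert-butyldimethylsilyloxy)-1-methoxyethene (silyl ketene acetal of methyl acetate) | C=C(OC)O[Si](C)(C)C(C)(C)C | starting material
8 | methyl (3R)-3-[(4S)-2-bromo-3,3-dimethyl-4-vinylcyclohex-1-en-1-yl]-3-[(trichlorosilyl)oxy]propanoate | COC(=O)C[C@@H](O[Si](Cl)(Cl)Cl)C1=C(Br)C(C)(C)[C@H](C=C)CC1 | intermediate
9 | methyl (3R)-3-[(4S)-2-bromo-3,3-dimethyl-4-vinylcyclohex-1-en-1-yl]-3-hydroxypropanoate | COC(=O)C[C@@H](O)C1=C(Br)C(C)(C)[C@H](C=C)CC1 | intermediate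
10 | methyl (3R)-3-[(4S)-2-lithio-3,3-dimethyl-4-vinylcyclohex-1-en-1-yl]-3-(lithiooxy)propanoate | COC(=O)C[C@@H](O[Li])C1=C([Li])C(C)(C)[C@H](C=C)CC1 | intermediate
11 | lithium alkoxide of (3R,6S)-3-hydroxy-7,7-dimethyl-6-vinyl-2,3,4,5,6,7-hexahydro-1H-inden-1-one | O=C1C[C@@H](O[Li])C2=C1C(C)(C)[C@H](C=C)CC2 | intermediate
12 | (3R,6S)-3-[(tert-butyldimethylsilyl)oxy]-7,7-dimethyl-6-vinyl-2,3,4,5,6,7-hexahydro-1H-inden-1-one | O=C1C[C@@H](O[Si](C)(C)C(C)(C)C)C2=C1C(C)(C)[C@H](C=C)CC2 | intermediate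
13 | (1R,5S)-1-[(tert-butyldimethylsilyl)oxy]-4,4-dimethyl-3-[(trimethylsilyl)oxy]-5-vinyl-4,5,6,7-tetrahydro-1H-indene | C[Si](C)(C)OC1=C[C@@H](O[Si](C)(C)C(C)(C)C)C2=C1C(C)(C)[C@H](C=C)CC2 | intermediate
14 | (2R,3S,6S)-2-bromo-3-[(tert-butyldimethylsilyl)oxy]-7,7-dimethyl-6-vinyl-2,3,4,5,6,7-hexahydro-1H-inden-1-one (Br trans to OTBS) | O=C1[C@H](Br)[C@@H](O[Si](C)(C)C(C)(C)C)C2=C1C(C)(C)[C@H](C=C)CC2 | intermediate
15 | but-2-ynal | CC#CC=O | starting material
16 | 2,3-dibromoprop-1-ene | C=C(Br)CBr | starting material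
17 | (2-bromoallyl)chromium dichloride (ligand-bound, trivalent chromium) | C=C(Br)C[Cr](Cl)Cl | intermediate
18 | (S)-[(2-bromohept-1-en-5-yn-4-yl)oxy]trimethylsilane | CC#C[C@@H](O[Si](C)(C)C)CC(Br)=C | intermediate
19 | (S)-2-bromohept-1-en-5-yn-4-ol | CC#C[C@@H](O)CC(Br)=C | intermediate
20 | (S)-tert-butyl[(2-bromohept-1-en-5-yn-4-yl)oxy]dimethylsilane | CC#C[C@@H](O[Si](C)(C)C(C)(C)C)CC(Br)=C | intermediate
21 | chloro{(2E,4S)-6-bromo-4-[(tert-butyldimethylsilyl)oxy]hepta-2,6-dien-2-yl}zirconocene (Zr trans to C6) | Cl[Zr](C1C=CC=C1)(C1C=CC=C1)/C(C)=C/[C@@H](O[Si](C)(C)C(C)(C)C)CC(Br)=C | intermediate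
22 | (4S,5E)-2-bromo-4-[(tert-butyldimethylsilyl)oxy]-6-iodohepta-1,5-diene | I/C(C)=C/[C@@H](O[Si](C)(C)C(C)(C)C)CC(Br)=C | intermediate
23 | (4S)-6-bromo-4-[(tert-butyldimethylsilyl)oxy]hepta-2,6-dien-2-yllithium (Li trans to C6) | [Li]/C(C)=C/[C@@H](O[Si](C)(C)C(C)(C)C)CC(Br)=C | intermediate
24 | {(4S)-6-bromo-4-[(tert-butyldimethylsilyl)oxy]hepta-2,6-dien-2-yl}cerium dichloride (Ce trans to C6) | Cl[Ce](Cl)/C(C)=C/[C@@H](O[Si](C)(C)C(C)(C)C)CC(Br)=C | intermediate
25 | dichlorocerium alkoxide of (1S,2R,3S,6S)-2-bromo-1-[(2E,4S)-6-bromo-4-[(tert-butyldimethylsilyl)oxy]hepta-2,6-dien-2-yl]-3-[(tert-butyldimethylsilyl)oxy]-7,7-dimethyl-6-vinyl-2,3,4,5,6,7-hexahydro-1H-inden-1-ol (alkenyl anti to Br) | Cl[Ce](Cl)O[C@]1(/C(C)=C/[C@@H](O[Si](C)(C)C(C)(C)C)CC(Br)=C)[C@H](Br)[C@@H](O[Si](C)(C)C(C)(C)C)C2=C1C(C)(C)[C@H](C=C)CC2 | intermediate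
26 | (2S,3R,6S)-2-[(2E,4S)-6-bromo-4-[(tert-butyldimethylsilyl)oxy]hepta-2,6-dien-2-yl]-3-[(tert-butyldimethylsilyl)oxy]-7,7-dimethyl-6-vinyl-2,3,4,5,6,7-hexahydro-1H-inden-1-one (side chain cis to OTBS) | O=C1[C@@H](/C(C)=C/[C@@H](O[Si](C)(C)C(C)(C)C)CC(Br)=C)[C@@H](O[Si](C)(C)C(C)(C)C)C2=C1C(C)(C)[C@H](C=C)CC2 | intermediate
27 | (3S,4E,6S,11R,16R)-6,16-bis[(tert-butyldimethylsilyl)oxy]-4,15,15-trimethyl-8-methylidenetricyclo[9.3.1.1(3,14)]hexadeca-1(14),4-dien-2-one | C=C1CC[C@@H]2CCC3=C(C(=O)[C@@H](/C(C)=C/[C@@H](O[Si](C)(C)C(C)(C)C)C1)[C@H]3O[Si](C)(C)C(C)(C)C)C2(C)C | intermediate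
28 | (3S,4E,6S,11R,16R)-6,16-dihydroxy-4,15,15-trimethyl-8-methylidenetricyclo[9.3.1.1(3,14)]hexadeca-1(14),4-dien-2-one | C=C1CC[C@@H]2CCC3=C(C(=O)[C@@H](/C(C)=C/[C@@H](O)C1)[C@H]3O)C2(C)C | intermediate
29 | (3S,4E,6S,11R,16R)-4,15,15-trimethyl-8-methylidene-2-oxotricyclo[9.3.1.1(3,14)]hexadeca-1(14),4-diene-6,16-diyl diacetate | C=C1CC[C@@H]2CCC3=C(C(=O)[C@@H](/C(C)=C/[C@@H](OC(C)=O)C1)[C@H]3OC(C)=O)C2(C)C | target

**Totals and risks**

Total step count: 12. Longest linear sequence: 9 steps (steps 1–5 and 9–12); the C4–C8 piece takes 3 steps (6–8) before it joins.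

The three steps most likely to fail:

Step 1. Vinyl Grignard reagents usually give lower enantioselectivity than alkyl ones in copper-catalysed conjugate addition, and the magnesium enolate is slow to methylate. Fallback: setting out from 1, the same copper-catalysed addition/methylation (ligand of the appropriate hand) is run with the alkyl reagent [2-(1,3-dioxan-2-yl)ethyl]magnesium bromide to give (S)-3-[2-(1,3-dioxan-2-yl)ethyl]-2,2-dimethylcyclohexan-1-one F1. PPTS in wet acetone then frees (S)-3-(2,2-dimethyl-3-oxocyclohexyl)propanal F2. Rhodium-catalysed transfer dehydroformylation ([Rh(cod)OMe]2, 4,5-bis(diphenylphosphino)-9,9-dimethylxanthene, 3-methoxybenzoic acid, norbornadiene, THF, 60 °C) removes the formyl carbon and comes back to the route at 4.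

Step 9. The organocerium may enolise or reduce the α-bromo ketone, attack syn to bromine (leading to an epoxide), or the cerium alkoxide may not rearrange cleanly. Fallback: setting out from 12 (with iodide 22), LiHMDS followed by zerovalent-palladium-catalysed α-alkenylation of the lithium enolate (Pd2(dba)3, P(t-Bu)3, THF) gives the thermodynamically preferred trans ketone (2R,3R,6S)-2-[(2E,4S)-6-bromo-4-[(tert-butyldimethylsilyl)oxy]hepta-2,6-dien-2-yl]-3-[(tert-butyldimethylsilyl)oxy]-7,7-dimethyl-6-vinyl-2,3,4,5,6,7-hexahydro-1H-inden-1-one F3. LiHMDS/TMSCl converts it into the trimethylsilyl dienol ether F4, and protonation at −78 °C (AcOH/THF) from the face anti to the C18 silyloxy group comes back to the route at 26. Any residual trans epimer cannot bridge to C1 and is filtered out at ring closure.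

Step 10 (the proposed new method). Nickel hydride may reduce the enone or the alkenyl bromide, isomerise the new exo-methylene, or give oligomers; fluoride may also erode the silyl ethers. Fallback (known chemistry): setting out from 26, 9-BBN (THF, rt) hydroborates only the monosubstituted vinyl group to give the B-alkyl-9-borabicyclo[3.3.1]nonane F5, which without isolation undergoes intramolecular B-alkyl Suzuki–Miyaura coupling with the 2-bromo-1-alkene (Pd(dppf)Cl2, AsPh3, Cs2CO3, DMF/THF/H2O, high dilution, rt) and comes back to the route at 27.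

**Further compounds**

F1 | step 1 | (S)-3-[2-(1,3-dioxan-2-yl)ethyl]-2,2-dimethylcyclohexan-1-one | O1CCCOC1CC[C@@H]2CCCC(=O)C2(C)C
F2 | step 1 | (S)-3-(2,2-dimethyl-3-oxocyclohexyl)propanal | O=CCC[C@@H]1CCCC(=O)C1(C)C
F3 | step 9 | (2R,3R,6S)-2-[(2E,4S)-6-bromo-4-[(tert-butyldimethylsilyl)oxy]hepta-2,6-dien-2-yl]-3-[(tert-butyldimethylsilyl)oxy]-7,7-dimethyl-6-vinyl-2,3,4,5,6,7-hexahydro-1H-inden-1-one | O=C1[C@H](/C(C)=C/[C@@H](O[Si](C)(C)C(C)(C)C)CC(Br)=C)[C@@H](O[Si](C)(C)C(C)(C)C)C2=C1C(C)(C)[C@H](C=C)CC2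
F4 | step 9 | (1S,5S)-2-[(2E,4S)-6-bromo-4-[(tert-butyldimethylsilyl)oxy]hepta-2,6-dien-2-yl]-1-[(tert-butyldimethylsilyl)oxy]-4,4-dimethyl-3-[(trimethylsilyl)oxy]-5-vinyl-4,5,6,7-tetrahydro-1H-indene | C[Si](C)(C)OC1=C(/C(C)=C/[C@@H](O[Si](C)(C)C(C)(C)C)CC(Br)=C)[C@@H](O[Si](C)(C)C(C)(C)C)C2=C1C(C)(C)[C@H](C=C)CC2
F5 | step 10 | (2S,3R,6R)-6-[2-(9-borabicyclo[3.3.1]nonan-9-yl)ethyl]-2-[(2E,4S)-6-bromo-4-[(tert-butyldimethylsilyl)oxy]hepta-2,6-dien-2-yl]-3-[(tert-butyldimethylsilyl)oxy]-7,7-dimethyl-2,3,4,5,6,7-hexahydro-1H-inden-1-one | O=C1[C@@H](/C(C)=C/[C@@H](O[Si](C)(C)C(C)(C)C)CC(Br)=C)[C@@H](O[Si](C)(C)C(C)(C)C)C2=C1C(C)(C)[C@H](CCB1C3CCCC1CCC3)CC2
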